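**Retrosynthetic overview**

- The target is traced back, through the O3 angelate and a protected C8 alcohol, to a bicyclic alcohol; ring B is the last ring formed, by making the C6–C7 bond.
- Disconnection C6–C7: C6 becomes one of two geminal methyl groups on C5 of a monocyclic ring A precursor; C7 becomes the CH= end of an allyl sulfone, C7=C11(CH3)–CH2SO2Ph, whose fragmentation leaves the C11=C12 isopropenyl group.
- Enabling feature: the C3 oxygen and C6 lie on the same face of ring A, 1,3 to each other across C4 (O–C3–C4–C5–C6), and C5 is quaternary. An oxygen radical on C3 can therefore reach one C5 methyl, and only that one, by 1,5-hydrogen transfer, so the ring closure also creates the C5 stereocentre.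
- Side chain: C8–C9 by alkoxyallylboration of a C10 aldehyde, the 3-methylbut-2-enoate on O9, and C7=C11 by cross-metathesis.
- Ring A is formed first by organocatalytic Michael addition and aldol condensation (C10), then two methyl cuprate additions and an enolate methylation (C5, C4). Order of rings: A (step 2), B (step 14).

Key step: step 14

Remark: locants follow eremophilane numbering (ring A = C1–C5 and C10, ring B = C5–C10, C11–C13 isopropenyl, C14 on C5, C15 on C4; α = below, β = above the usual drawing). The C7=C11 geometry of the allyl sulfone intermediates is drawn E, but either isomer should give the same product in the key step.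

**Route**

Step 1
Reactants: 1 3-(benzyloxy)propanal; 2 but-3-en-2-one
Product: 3 (R)-2-[(benzyloxy)methyl]-5-oxohexanal
Conditions: (R)-α,α-diphenylprolinol trimethylsilyl ether (5 mol %), ethyl 3,4-dihydroxybenzoate (20 mol %), neat, 4 °C
Reagents that add atoms: none
Why: Enamine-catalysed asymmetric Michael addition of an aldehyde to an enone, in which the E-enamine of 1 adds to 2 on the face left open by the diphenyl(silyloxy)methyl group of the (R)-catalyst and so sets C10 as (R) in 3.

Step 2
Reactants: 3 (R)-2-[(benzyloxy)methyl]-5-oxohexanal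
Product: 4 (S)-4-[(benzyloxy)methyl]cyclohex-2-en-1-one
Conditions: LiOH (0.3 equiv), i-PrOH, 20 °C
Reagents that add atoms: none
Why: Intramolecular aldol condensation (6-enolexo) of the methyl ketone onto the aldehyde closes ring A under mild base that should leave the γ-stereocentre C10 untouched.

Step 3
Reactants: 4 (S)-4-[(benzyloxy)methyl]cyclohex-2-en-1-one
Product: 5 {[(3R,4S)-4-[(benzyloxy)methyl]-3-methylcyclohex-1-en-1-yl]oxy}trimethylsilane
Conditions: Me2CuLi, TMSCl, THF, −78 °C; Et3N
Reagents that add atoms: lithium dimethylcuprate, [Li+].C[Cu-]C; chlorotrimethylsilane, C[Si](C)(C)Cl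
Why: Chlorotrimethylsilane-accelerated cuprate conjugate addition places a methyl on C5 anti to the C10 substituent and traps the enolate regiospecifically as the C3–C4 silyl enol ether (the C5 centre is temporary).

Step 4
Reactants: 5 {[(3R,4S)-4-[(benzyloxy)methyl]-3-methylcyclohex-1-en-1-yl]oxy}trimethylsilane
Product: 6 (S)-4-[(benzyloxy)methyl]-3-methylcyclohex-2-en-1-one
Conditions: Pd(OAc)2 (10 mol %), O2 (1 atm), DMSO, 25 °C
Reagents that add atoms: none
Why: Saegusa–Ito oxidation of the regiodefined silyl enol ether restores the C4=C5 enone, now carrying the first C5 methyl.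

Step 5
Reactants: 6 (S)-4-[(benzyloxy)methyl]-3-methylcyclohex-2-en-1-one
Product: 8 (2R,4S)-4-[(benzyloxy)methyl]-2,3,3-trimethylcyclohexan-1-one, via lithium enolate 7 (not isolated)
Conditions: Me2CuLi, Et2O, −20 °C; then MeI, HMPA, −40 → 0 °C
Reagents that add atoms: lithium dimethylcuprate, [Li+].C[Cu-]C; iodomethane, CI
Why: Cuprate conjugate addition makes C5 a gem-dimethyl carbon (no stereocentre), and the regiodefined enolate is then C-methylated at C4 through a chair-like transition state on the face opposite to the 1,3-related C10 arm, which sets C4 trans to C10 under kinetic control.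

Step 6
Reactants: 8 (2R,4S)-4-[(benzyloxy)methyl]-2,3,3-trimethylcyclohexan-1-one
Product: 9 (2R,4S)-4-(hydroxymethyl)-2,3,3-trimethylcyclohexan-1-one
Conditions: H2 (1 atm), Pd/C (10%), EtOAc, 20 °C
Reagents that add atoms: none
Why: Hydrogenolysis of the benzyl ether over palladium, which should not touch the ketone or either stereocentre.

Step 7
Reactants: 9 (2R,4S)-4-(hydroxymethyl)-2,3,3-trimethylcyclohexan-1-one
Product: 10 (1S,3R)-2,2,3-trimethyl-4-oxocyclohexane-1-carbaldehyde
Conditions: Dess–Martin periodinane, NaHCO3, CH2Cl2, 0 °C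
Reagents that add atoms: none
Why: Dess–Martin oxidation under buffered, non-basic conditions should give the aldehyde without epimerising C10 or C4.

Step 8
Reactants: 10 (1S,3R)-2,2,3-trimethyl-4-oxocyclohexane-1-carbaldehyde; 11 3-(methoxymethoxy)prop-1-ene
Product: 13 (2R,4S)-4-[(1R,2R)-1-hydroxy-2-(methoxymethoxy)but-3-en-1-yl]-2,3,3-trimethylcyclohexan-1-one, via allylborane 12 (not isolated)
Conditions: 11, s-BuLi, THF, −78 °C; (−)-Ipc2BOMe; BF3·OEt2; then 10, −78 °C; pH 7 buffer, H2O2, 0 °C
Reagents that add atoms: none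
Why: Brown-type alkoxyallylboration, in which the (Z)-γ-alkoxyallylborane adds to the aldehyde only (the hindered ketone is inert at −78 °C) through a chair-like six-membered transition state that gives the syn C8/C9 pair, with C9 set (R) by the isopinocampheyl groups in the sense matched with Felkin–Anh attack anti to the quaternary C5.

Step 9
Reactants: 13 (2R,4S)-4-[(1R,2R)-1-hydroxy-2-(methoxymethoxy)but-3-en-1-yl]-2,3,3-trimethylcyclohexan-1-one; 14 3-methylbut-2-enoyl chloride
Product: 15 (1R,2R)-2-(methoxymethoxy)-1-[(1S,3R)-2,2,3-trimethyl-4-oxocyclohexyl]but-3-en-1-yl 3-methylbut-2-enoate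
Conditions: pyridine, DMAP (cat.), CH2Cl2, 0 → 25 °C
Reagents that add atoms: none
Why: Acylation of the C9 hydroxyl by the acid chloride under nucleophilic catalysis, with pyridine instead of a stronger amine to avoid the vinylketene pathway that would move the double bond out of conjugation.

Step 10
Reactants: 16 3-chloro-2-methylprop-1-ene; 17 sodium benzenesulfinate
Product: 18 [(2-methylprop-2-en-1-yl)sulfonyl]benzene
Conditions: DMF, 60 °C
Reagents that add atoms: none
Why: SN2 S-alkylation of the sulfinate by the allylic chloride gives the allyl sulfone.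

Step 11
Reactants: 15 (1R,2R)-2-(methoxymethoxy)-1-[(1S,3R)-2,2,3-trimethyl-4-oxocyclohexyl]but-3-en-1-yl 3-methylbut-2-enoate; 18 [(2-methylprop-2-en-1-yl)sulfonyl]benzene
Product: 19 (1R,2R,3E)-2-(methoxymethoxy)-4-methyl-5-(phenylsulfonyl)-1-[(1S,3R)-2,2,3-trimethyl-4-oxocyclohexyl]pent-3-en-1-yl 3-methylbut-2-enoate
Conditions: 18 (5 equiv), second-generation Hoveyda–Grubbs catalyst RuCl2(H2IMes)(=CH-C6H4-2-O-i-Pr) (10 mol %), CH2Cl2, 40 °C
Reagents that add atoms: none
Why: Olefin cross-metathesis of the terminal vinyl group with an excess of the 1,1-disubstituted partner builds the C7=C11 trisubstituted allyl sulfone, while the trisubstituted enoate should stay inert.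

Step 12
Reactants: 19 (1R,2R,3E)-2-(methoxymethoxy)-4-methyl-5-(phenylsulfonyl)-1-[(1S,3R)-2,2,3-trimethyl-4-oxocyclohexyl]pent-3-en-1-yl 3-methylbut-2-enoate
Product: 20 (1R,2R,3E)-1-[(1S,3R,4R)-4-hydroxy-2,2,3-trimethylcyclohexyl]-2-(methoxymethoxy)-4-methyl-5-(phenylsulfonyl)pent-3-en-1-yl 3-methylbut-2-enoate
Conditions: (S)-2-methyl-CBS-oxazaborolidine (0.5 equiv), catecholborane, toluene, −78 → −40 °C; then H2O
Reagents that add atoms: none
Why: Corey–Bakshi–Shibata reduction, in which the (S)-catalyst tells the branched C4 side from the C2 methylene and delivers hydride to the β face, the face that the axial α-methyl on C5 leaves open, to give the axial (3R) hydroxyl cis to the C10 arm.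

Step 13
Reactants: 20 (1R,2R,3E)-1-[(1S,3R,4R)-4-hydroxy-2,2,3-trimethylcyclohexyl]-2-(methoxymethoxy)-4-methyl-5-(phenylsulfonyl)pent-3-en-1-yl 3-methylbut-2-enoate
Product: 21 (1R,2R,3E)-2-(methoxymethoxy)-4-methyl-1-[(1S,3R,4R)-2,2,3-trimethyl-4-{[(4-nitrophenyl)sulfanyl]oxy}cyclohexyl]-5-(phenylsulfonyl)pent-3-en-1-yl 3-methylbut-2-enoate
Conditions: 4-O2NC6H4SCl, Et3N, CH2Cl2, −78 °C, dark
Reagents that add atoms: 4-nitrobenzenesulfenyl chloride, [O-][N+](=O)c1ccc(SCl)cc1
Why: O-Sulfenylation of the alcohol with an arenesulfenyl chloride, in which no bond to C3 is broken, so the configuration is retained.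

Step 14
Reactants: 21 (1R,2R,3E)-2-(methoxymethoxy)-4-methyl-1-[(1S,3R,4R)-2,2,3-trimethyl-4-{[(4-nitrophenyl)sulfanyl]oxy}cyclohexyl]-5-(phenylsulfonyl)pent-3-en-1-yl 3-methylbut-2-enoate
Product: 22 (3R,4R,5R,7R,8R,9R,10S)-3-hydroxy-8-(methoxymethoxy)eremophil-11-en-9-yl 3-methylbut-2-enoate
Conditions: hν (350 nm), benzene (0.005 M), Ar, 20 °C
Reagents that add atoms: none
Why: Proposed new method: light cleaves the S–O bond of the sulfenate, the C3 alkoxy radical takes a hydrogen atom through a six-membered transition state (O–C3–C4–C5–C–H) from the C5 methyl that is 1,3-diaxial to it, the primary C6 radical adds 6-exo-trig to C7 of the allyl sulfone, and β-scission of the C12–S bond expels PhSO2•, which leaves the C11=C12 isopropenyl group and ends as the thiosulfonate by coupling with the arylthiyl radical or its disulfide. The closest known reaction types are the Barton-type remote functionalisation by alkoxy radicals from photolysed nitrite or sulfenate esters, in which δ-carbon radicals have been captured by tethered alkenes, and the allylation of such δ-carbon radicals with allyl sulfones by addition and β-fragmentation; their union in a ring-closing relay on a gem-dimethyl group is what is new. Ring B closes in the 6-exo-trig radical mode, and the cis ring fusion follows because the methyl that reacts and the C10 side arm are both on the α face of ring A. C5 becomes a stereocentre by choice between its two methyls, which the C3 oxygen controls because only the cis, syn-axial methyl is within reach, and C7 is set by a chair-like transition state with the C9 ester, the C8 ether and the sulfonyl-bearing alkene arm equatorial, which puts the new isopropenyl group β. The step needs hydrogen transfer to outrun β-scission of the alkoxy radical and ring closure to outrun radical coupling and a 1,5-hydrogen shift from C8; the short O···H distance of the 1,3-diaxial pair in the chair that keeps the side arm equatorial secures the first, and the absence of any hydrogen donor, the low standing concentration of the self-dimerising thiyl radical and the polarity mismatch of an alkyl radical with the α-oxygenated C8–H secure the second.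

Step 15
Reactants: 22 (3R,4R,5R,7R,8R,9R,10S)-3-hydroxy-8-(methoxymethoxy)eremophil-11-en-9-yl 3-methylbut-2-enoate; 23 (Z)-2-methylbut-2-enoic acid (angelic acid)
Product: 25 (3R,4R,5R,7R,8R,9R,10S)-8-(methoxymethoxy)-9-[(3-methylbut-2-enoyl)oxy]eremophil-11-en-3-yl (Z)-2-methylbut-2-enoate, via mixed anhydride 24 (not isolated)
Conditions: 23, 2,4,6-Cl3C6H2COCl, Et3N, toluene, 20 °C; then 22, toluene, 80 °C
Reagents that add atoms: none
Why: Yamaguchi esterification through the mixed anhydride, run without DMAP so that the (Z)-2-methylbut-2-enoyl group should not isomerise to the E isomer, on the only free hydroxyl (equatorial at C3).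

Step 16
Reactants: 25 (3R,4R,5R,7R,8R,9R,10S)-8-(methoxymethoxy)-9-[(3-methylbut-2-enoyl)oxy]eremophil-11-en-3-yl (Z)-2-methylbut-2-enoate
Product: 26 (3R,4R,5R,7R,8R,9R,10S)-8-hydroxy-9-[(3-methylbut-2-enoyl)oxy]eremophil-11-en-3-yl (Z)-2-methylbut-2-enoate
Conditions: ZnBr2, n-PrSH, CH2Cl2, 0 °C, 10 min
Reagents that add atoms: none
Why: Lewis acid and thiol cleavage of the methoxymethyl acetal (transfer of the methoxymethyl group to sulfur) under conditions that should leave esters and alkenes alone and give no time for acyl migration from O9 to O8.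

Step 17
Reactants: 26 (3R,4R,5R,7R,8R,9R,10S)-8-hydroxy-9-[(3-methylbut-2-enoyl)oxy]eremophil-11-en-3-yl (Z)-2-methylbut-2-enoate
Product: 27 (3R,4R,5R,7R,9R,10S)-9-[(3-methylbut-2-enoyl)oxy]-8-oxoeremophil-11-en-3-yl (Z)-2-methylbut-2-enoate (CNP0375730.2)
Conditions: Dess–Martin periodinane, NaHCO3, CH2Cl2, 0 °C
Reagents that add atoms: none
Why: Dess–Martin oxidation of the C8 alcohol under buffered conditions, mild enough that C7 and C9 should not epimerise and the C11=C12 double bond should not move into conjugation.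

**Compound list**

1 | 3-(benzyloxy)propanal | O=CCCOCc1ccccc1 | starting material
2 | but-3-en-2-one | CC(=O)C=C | starting material
3 | (R)-2-[(benzyloxy)methyl]-5-oxohexanal | O=C[C@H](CCC(C)=O)COCc1ccccc1 | intermediate
4 | (S)-4-[(benzyloxy)methyl]cyclohex-2-en-1-one | O=C1C=C[C@H](CC1)COCc1ccccc1 | intermediate
5 | {[(3R,4S)-4-[(benzyloxy)methyl]-3-methylcyclohex-1-en-1-yl]oxy}trimethylsilane | C[Si](C)(C)OC1=C[C@H](C)[C@H](CC1)COCc1ccccc1 | intermediate
6 | (S)-4-[(benzyloxy)methyl]-3-methylcyclohex-2-en-1-one | O=C1C=C(C)[C@H](CC1)COCc1ccccc1 | intermediate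
7 | lithium (S)-4-[(benzyloxy)methyl]-3,3-dimethylcyclohex-1-en-1-olate | [Li+].[O-]C1=CC(C)(C)[C@H](CC1)COCc1ccccc1 | intermediate
8 | (2R,4S)-4-[(benzyloxy)methyl]-2,3,3-trimethylcyclohexan-1-one | O=C1[C@H](C)C(C)(C)[C@H](CC1)COCc1ccccc1 | intermediate
9 | (2R,4S)-4-(hydroxymethyl)-2,3,3-trimethylcyclohexan-1-one | O=C1[C@H](C)C(C)(C)[C@H](CC1)CO | intermediate
10 | (1S,3R)-2,2,3-trimethyl-4-oxocyclohexane-1-carbaldehyde | O=C1[C@H](C)C(C)(C)[C@H](CC1)C=O | intermediate
11 | 3-(methoxymethoxy)prop-1-ene | C=CCOCOC | starting material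
12 | [(Z)-3-(methoxymethoxy)prop-2-en-1-yl]bis(isopinocampheyl)borane, from (−)-Ipc2BOMe | COCO/C=C\CB([C@@H]1C[C@@H]2C[C@H]([C@H]1C)C2(C)C)[C@@H]1C[C@@H]2C[C@H]([C@H]1C)C2(C)C | intermediate
13 | (2R,4S)-4-[(1R,2R)-1-hydroxy-2-(methoxymethoxy)but-3-en-1-yl]-2,3,3-trimethylcyclohexan-1-one | O=C1[C@H](C)C(C)(C)[C@H](CC1)[C@@H](O)[C@H](OCOC)C=C | intermediate
14 | 3-methylbut-2-enoyl chloride | CC(C)=CC(Cl)=O | starting material
15 | (1R,2R)-2-(methoxymethoxy)-1-[(1S,3R)-2,2,3-trimethyl-4-oxocyclohexyl]but-3-en-1-yl 3-methylbut-2-enoate | O=C1[C@H](C)C(C)(C)[C@H](CC1)[C@@H](OC(=O)C=C(C)C)[C@H](OCOC)C=C | intermediate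
16 | 3-chloro-2-methylprop-1-ene | C=C(C)CCl | starting material
17 | sodium benzenesulfinate | [Na+].[O-]S(=O)c1ccccc1 | starting material
18 | [(2-methylprop-2-en-1-yl)sulfonyl]benzene | C=C(C)CS(=O)(=O)c1ccccc1 | intermediate
19 | (1R,2R,3E)-2-(methoxymethoxy)-4-methyl-5-(phenylsulfonyl)-1-[(1S,3R)-2,2,3-trimethyl-4-oxocyclohexyl]pent-3-en-1-yl 3-methylbut-2-enoate | O=C1[C@H](C)C(C)(C)[C@H](CC1)[C@@H](OC(=O)C=C(C)C)[C@H](OCOC)/C=C(\C)CS(=O)(=O)c1ccccc1 | intermediate
20 | (1R,2R,3E)-1-[(1S,3R,4R)-4-hydroxy-2,2,3-trimethylcyclohexyl]-2-(methoxymethoxy)-4-methyl-5-(phenylsulfonyl)pent-3-en-1-yl 3-methylbut-2-enoate | O[C@H]1[C@H](C)C(C)(C)[C@H](CC1)[C@@H](OC(=O)C=C(C)C)[C@H](OCOC)/C=C(\C)CS(=O)(=O)c1ccccc1 | intermediate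
21 | (1R,2R,3E)-2-(methoxymethoxy)-4-methyl-1-[(1S,3R,4R)-2,2,3-trimethyl-4-{[(4-nitrophenyl)sulfanyl]oxy}cyclohexyl]-5-(phenylsulfonyl)pent-3-en-1-yl 3-methylbut-2-enoate | [O-][N+](=O)c1ccc(SO[C@H]2[C@H](C)C(C)(C)[C@H](CC2)[C@@H](OC(=O)C=C(C)C)[C@H](OCOC)/C=C(\C)CS(=O)(=O)c2ccccc2)cc1 | intermediate
22 | (3R,4R,5R,7R,8R,9R,10S)-3-hydroxy-8-(methoxymethoxy)eremophil-11-en-9-yl 3-methylbut-2-enoate | C=C(C)[C@H]1C[C@@]2(C)[C@H](CC[C@@H](O)[C@@H]2C)[C@@H](OC(=O)C=C(C)C)[C@@H]1OCOC | intermediate
23 | (Z)-2-methylbut-2-enoic acid (angelic acid) | C/C=C(/C)C(=O)O | starting material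
24 | (Z)-2-methylbut-2-enoic 2,4,6-trichlorobenzoic anhydride | C/C=C(/C)C(=O)OC(=O)c1c(Cl)cc(Cl)cc1Cl | intermediate
25 | (3R,4R,5R,7R,8R,9R,10S)-8-(methoxymethoxy)-9-[(3-methylbut-2-enoyl)oxy]eremophil-11-en-3-yl (Z)-2-methylbut-2-enoate | C=C(C)[C@H]1C[C@@]2(C)[C@H](CC[C@@H](OC(=O)/C(C)=C\C)[C@@H]2C)[C@@H](OC(=O)C=C(C)C)[C@@H]1OCOC | intermediate
26 | (3R,4R,5R,7R,8R,9R,10S)-8-hydroxy-9-[(3-methylbut-2-enoyl)oxy]eremophil-11-en-3-yl (Z)-2-methylbut-2-enoate | C=C(C)[C@H]1C[C@@]2(C)[C@H](CC[C@@H](OC(=O)/C(C)=C\C)[C@@H]2C)[C@@H](OC(=O)C=C(C)C)[C@@H]1O | intermediate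
27 | (3R,4R,5R,7R,9R,10S)-9-[(3-methylbut-2-enoyl)oxy]-8-oxoeremophil-11-en-3-yl (Z)-2-methylbut-2-enoate | C=C(C)[C@H]1C[C@@]2(C)[C@H](CC[C@@H](OC(=O)/C(C)=C\C)[C@@H]2C)[C@@H](OC(=O)C=C(C)C)C1=O | target

**Step count and risks**

Total step count: 17. Longest linear sequence: 16 steps (steps 1–9 and 11–17); step 10 is a one-step branch.

Steps most likely to fail:

1. Step 14 (bears the label "Proposed new method:"). The alkoxy radical may fragment by β-scission (opening ring A) before it abstracts hydrogen. The C6 radical may also be intercepted, by coupling with the arylthiyl radical or by a 1,5-hydrogen shift from C8, before the slower 6-exo closure. The fallback uses known chemistry and separates the two events. It sets out from 20: a hypoiodite reaction (PhI(OAc)2, I2, cyclohexane, visible light, 20 °C, sub-stoichiometric oxidant) should iodinate the same syn-axial methyl and give the neopentyl iodide (1R,2R,3E)-1-[(1S,2R,3R,4R)-4-hydroxy-2-(iodomethyl)-2,3-dimethylcyclohexyl]-2-(methoxymethoxy)-4-methyl-5-(phenylsulfonyl)pent-3-en-1-yl 3-methylbut-2-enoate F1, which as a neopentyl halide should be slow to close to the cyclic ether. A conventional tin hydride radical cyclisation (Bu3SnH by slow addition, AIBN, benzene, 80 °C; 6-exo-trig addition, then β-elimination of the sulfonyl radical) should then give 22, where the fallback comes back to the route.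

2. Step 5. The methylation of the enolate may show poor facial selectivity, or the kinetically formed trans C4/C10 ketone may equilibrate to the more stable cis isomer, and over-alkylation may compete. The fallback sets the C4 centre by a hydroxyl-directed hydrogenation instead, and sets out from 6. Cuprate addition as before, with capture of the enolate by dimethyl(methylidene)ammonium iodide, should give the Mannich base (4S)-4-[(benzyloxy)methyl]-2-[(dimethylamino)methyl]-3,3-dimethylcyclohexan-1-one F2. Quaternisation with MeI and elimination with NaHCO3 should give the enone (S)-4-[(benzyloxy)methyl]-3,3-dimethyl-2-methylidenecyclohexan-1-one F3. Corey–Bakshi–Shibata reduction with the (S)-catalyst should give the allylic alcohol (1R,4S)-4-[(benzyloxy)methyl]-3,3-dimethyl-2-methylidenecyclohexan-1-ol F4. Hydrogenation with [Ir(cod)(PCy3)(py)]PF6 and H2 in CH2Cl2 should deliver hydrogen to C4 from the hydroxyl face and give the trans alcohol (1R,2R,4S)-4-[(benzyloxy)methyl]-2,3,3-trimethylcyclohexan-1-ol F5. Dess–Martin oxidation then returns to the route at 8.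

3. Step 11. The cross-metathesis may stall because the 1,1-disubstituted sulfone loads poorly onto the catalyst and the vinyl group sits next to a branched allylic ether, so that catalyst decay or homodimerisation takes over. The fallback builds the allyl sulfone in stages and sets out from 15. Cross-metathesis with 2-methylprop-2-enal (same catalyst) should give the enal (1R,2R,3E)-2-(methoxymethoxy)-4-methyl-5-oxo-1-[(1S,3R)-2,2,3-trimethyl-4-oxocyclohexyl]pent-3-en-1-yl 3-methylbut-2-enoate F6. Aldehyde-selective reduction with NaBH(OAc)3 should give the allylic alcohol (1R,2R,3E)-5-hydroxy-2-(methoxymethoxy)-4-methyl-1-[(1S,3R)-2,2,3-trimethyl-4-oxocyclohexyl]pent-3-en-1-yl 3-methylbut-2-enoate F7. An Appel reaction (CBr4, PPh3) should give the allylic bromide (1R,2R,3E)-5-bromo-2-(methoxymethoxy)-4-methyl-1-[(1S,3R)-2,2,3-trimethyl-4-oxocyclohexyl]pent-3-en-1-yl 3-methylbut-2-enoate F8. Displacement with 17 in DMF then comes back to the route at 19.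

**Further compounds**

F1 | step 14 | (1R,2R,3E)-1-[(1S,2R,3R,4R)-4-hydroxy-2-(iodomethyl)-2,3-dimethylcyclohexyl]-2-(methoxymethoxy)-4-methyl-5-(phenylsulfonyl)pent-3-en-1-yl 3-methylbut-2-enoate | O[C@H]1[C@H](C)[C@@](C)(CI)[C@H](CC1)[C@@H](OC(=O)C=C(C)C)[C@H](OCOC)/C=C(\C)CS(=O)(=O)c1ccccc1
F2 | step 5 | (4S)-4-[(benzyloxy)methyl]-2-[(dimethylamino)methyl]-3,3-dimethylcyclohexan-1-one | O=C1C(CN(C)C)C(C)(C)[C@H](CC1)COCc1ccccc1
F3 | step 5 | (S)-4-[(benzyloxy)methyl]-3,3-dimethyl-2-methylidenecyclohexan-1-one | O=C1C(=C)C(C)(C)[C@H](CC1)COCc1ccccc1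
F4 | step 5 | (1R,4S)-4-[(benzyloxy)methyl]-3,3-dimethyl-2-methylidenecyclohexan-1-ol | O[C@H]1C(=C)C(C)(C)[C@H](CC1)COCc1ccccc1
F5 | step 5 | (1R,2R,4S)-4-[(benzyloxy)methyl]-2,3,3-trimethylcyclohexan-1-ol | O[C@H]1[C@H](C)C(C)(C)[C@H](CC1)COCc1ccccc1
F6 | step 11 | (1R,2R,3E)-2-(methoxymethoxy)-4-methyl-5-oxo-1-[(1S,3R)-2,2,3-trimethyl-4-oxocyclohexyl]pent-3-en-1-yl 3-methylbut-2-enoate | O=C1[C@H](C)C(C)(C)[C@H](CC1)[C@@H](OC(=O)C=C(C)C)[C@H](OCOC)/C=C(\C)C=O
F7 | step 11 | (1R,2R,3E)-5-hydroxy-2-(methoxymethoxy)-4-methyl-1-[(1S,3R)-2,2,3-trimethyl-4-oxocyclohexyl]pent-3-en-1-yl 3-methylbut-2-enoate | O=C1[C@H](C)C(C)(C)[C@H](CC1)[C@@H](OC(=O)C=C(C)C)[C@H](OCOC)/C=C(\C)CO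
F8 | step 11 | (1R,2R,3E)-5-bromo-2-(methoxymethoxy)-4-methyl-1-[(1S,3R)-2,2,3-trimethyl-4-oxocyclohexyl]pent-3-en-1-yl 3-methylbut-2-enoate | O=C1[C@H](C)C(C)(C)[C@H](CC1)[C@@H](OC(=O)C=C(C)C)[C@H](OCOC)/C=C(\C)CBr
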